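6 questions stand on these flasks, and two colleagues read the same runs in two ways.

- the flask that comes out highest in amount of target, in percent of the starting material charged, or "all alike" when all lie within 1.5 percentage points (oak / alder / ash / birch / elm / all alike)
- target at the end, in percent of the starting material charged, oak
- target at the end, in percent of the starting material charged, alder
- target at the end, in percent of the starting material charged, ash
- target at the end, in percent of the starting material charged, birch
- target at the end, in percent of the starting material charged, elm

in all of them: enzyme 1.1 µM; added ligand 5.6 µM; impurity 0.48 µM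
- east: starting material 0.080 M; second substrate 0.040 M; run made earlier
- west: starting material 0.080 M; second substrate 0.027 M; run made earlier
- south-west: starting material 0.080 M; second substrate 0.060 M; run made earlier
- oak: starting material 0.080 M; second substrate 0.0400 M; everything together at the start; time 1.5 h
- alder: starting material 0.080 M; second substrate 0.0400 M (in portions, 4, over 20 min); first portion at the start, last at 20 min; time 1.5 h
- ash: starting material 0.080 M; second substrate 0.0400 M (fed, over 20 min); all else is in the flask from the start; the feed brings no volume worth counting; time 1.5 h
- birch: starting material 0.080 M (fed, over 5.0 min); second substrate 0.0400 M; all else is in the flask from the start; the feed brings no volume worth counting; time 1.5 h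
- elm: starting material 0.080 M (fed, over 20 min); second substrate 0.0400 M; all else is in the flask from the start; the feed brings no volume worth counting; time 1.5 h

| run | time / min | target / % | starting material / % |
|---|---|---|---|
| east | 5.00 | 11.6 | 87.5 |
| east | 15.0 | 23.3 | 76.1 |
| east | 25.0 | 28.6 | 70.9 |
| east | 40.0 | 32.9 | 67.0 |
| east | 50.0 | 35.0 | 66.2 |
| east | 80.0 | 37.0 | 63.4 |
| east | 90.0 | 37.4 | 62.6 |
| west | 15.0 | 16.8 | 83.1 |
| west | 30.0 | 21.6 | 77.5 |
| west | 50.0 | 24.7 | 75.9 |
| west | 60.0 | 25.9 | 74.7 |
| west | 80.0 | 26.3 | 73.7 |
| west | 90.0 | 26.2 | 73.3 |
| west | 120 | 27.0 | 72.6 |
| south-west | 8.00 | 21.9 | 78.3 |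
| south-west | 12.0 | 27.7 | 72.0 |
| south-west | 20.0 | 35.9 | 64.3 |
| south-west | 30.0 | 41.8 | 58.7 |
| south-west | 50.0 | 47.2 | 53.5 |
| south-west | 80.0 | 50.8 | 49.0 |
| south-west | 120 | 53.4 | 46.8 |

(standard deviation of a reading: 0.3 percentage points)

- the earlier runs were read with a standard deviation of 0.3 percentage points

The first colleague asks for the end state. Of the two substrates, second substrate is the limiting reagent, with 0.0400 M against 0.080 M of starting material. Taken one to one, that puts a ceiling of 50.0% on target. She points to the west run, which still creeps from 26.2% at 90.0 min to 27.0% at 120 min. So she calls the runs slow, not finished. Order of addition leaves the ceiling where it is, so she expects the flasks within 1.5 points.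

The second colleague asks how fast that end is approached. He writes the rate as k(t) times c(starting material) times c(second substrate), with k falling in time. His quantity is the exposure, the integral of k from the start. One reading gives it: take the logarithm of the fraction left of starting material over the fraction left of second substrate, and divide by the difference of the charges.

The east run gives 9.05 L mol⁻¹ by 15.0 min and 22.7 L mol⁻¹ by 90.0 min. The west run, with its different c(second substrate), gives 22.5 L mol⁻¹ by 90.0 min. So on these readings exposure runs as a clock, and 39.9% of the east run's exposure to 90.0 min had passed by 15.0 min.

I side with him and reckon this way. An addition spread over a time arrives on average at its mid-point, here 10.0 min for the slow flasks. The lost exposure is what the east run had gathered by that mid-point, which I take as the mean of its values at 5.00 min and 15.0 min, 6.28 L mol⁻¹. I let a slow flask run like oak on what remains, which gives me 32.5%. Oak carries the east charges, so it should repeat 37.4%.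

The forecast, from the clock side, names oak: oak 37.4%, alder 32.2%, ash 32.2%, birch 36.1%, elm 32.4%. Its ground: “Any delay in feeding wastes the early, live enzyme, so the all-at-once flask wins.” Its ash figure lies 0.30 points below mine.

The flask gives oak at 37.5%, with alder 31.7%, ash 31.6%, birch 35.5% and elm 30.4%.

    starting material + enzyme ⇌ starting complex (K = 5.10 L mol⁻¹, k = 8800 L mol⁻¹ s⁻¹)
    second substrate + starting complex ⇌ ternary complex (K = 54.0 L mol⁻¹, k = 16000 L mol⁻¹ s⁻¹)
    ternary complex → enzyme + target (k = 250 s⁻¹)
    enzyme + added ligand ⇌ idle complex (K = 3.70 × 10⁶ L mol⁻¹, k = 200 L mol⁻¹ s⁻¹)
    enzyme + impurity → spent catalyst (k = 46000 L mol⁻¹ s⁻¹)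

Her ceiling has its region in time. Left ten times as long, to 15.0 h, oak holds 48.9% and elm 48.5%, inside her margin. Elm at the end lies 2.1 points below my figure. Now take elm stopped at 40 min. The east run's exposure by then is 16.8 L mol⁻¹, and subtracting the lost exposure gives 25.6%. That flask holds 23.0%.

(The data come from a simulation with constants of no real substance; noise was put on by code.)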